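**Retrosynthetic overview**

1. Feature: rings A (benzoic acid ring) and B (phenoxy ring) are both 5-pentylresorcinol units, and the C5 chains at C6 of ring A and C6' of ring B differ only by the C=O on the benzylic carbon of the ring A chain, ortho to the C1 carboxyl.
2. Last disconnections: the two ring B phenols go back to methoxymethyl ethers, and the 2-acylbenzoic acid goes back to a 3-butylphthalide (saponification, then oxidation of the benzylic alcohol).
3. Key disconnection: the phthalide C3–O bond, made by ester-guided benzylic C–H oxygenation of the ring A pentyl chain in a diaryl ether that carries two identical pentyl chains.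
4. Diaryl ether C2–O bond: palladium-catalysed C–O coupling of the ring A aryl triflate (from methyl olivetolate) with the ring B phenol (from olivetol), chosen because a chelated salicylate phenol and a doubly ortho-substituted, electron-rich aryl bromide are a poor pair for an Ullmann coupling.
5. Rings: both benzene rings are bought; the only ring made is the γ-lactone (step 7), which is opened again in step 8.

Key step: step 7

Assumption: a 2-acylbenzoic acid equilibrates with its cyclic 3-hydroxyphthalide tautomer; 16 and 17 are written in the open keto acid form of the target SMILES.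

**Route**

Step 1
Reactants: 1 methyl olivetolate (methyl 2,4-dihydroxy-6-pentylbenzoate)
Product: 2 methyl 2-hydroxy-4-methoxy-6-pentylbenzoate
Conditions: MeI (1.1 equiv), K2CO3, acetone, 40 °C
Reagents that add atoms: iodomethane, CI
Why: Williamson ether synthesis, selective because the 2-hydroxyl is hydrogen-bonded to the ester carbonyl and is much less acidic and nucleophilic than the 4-hydroxyl.

Step 2
Reactants: 2 methyl 2-hydroxy-4-methoxy-6-pentylbenzoate
Product: 3 methyl 4-methoxy-6-pentyl-2-(trifluoromethylsulfonyloxy)benzoate
Conditions: Tf2O, pyridine, CH2Cl2, 0 °C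
Reagents that add atoms: trifluoromethanesulfonic anhydride, O=S(=O)(OS(=O)(=O)C(F)(F)F)C(F)(F)F
Why: O-sulfonylation of a salicylate phenol with triflic anhydride and pyridine is standard and turns the C2 oxygen into a leaving group for palladium.

Step 3
Reactants: 4 olivetol (5-pentylbenzene-1,3-diol)
Product: 5 1,3-bis(methoxymethoxy)-5-pentylbenzene
Conditions: MeOCH2Cl, i-Pr2NEt, CH2Cl2, 0 °C to rt
Reagents that add atoms: chloromethyl methyl ether, COCCl
Why: O-alkylation of both phenols to acetal ethers that should withstand the organolithium, palladium, amide base and permanganate steps and come off in aqueous acid.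

Step 4
Reactants: 5 1,3-bis(methoxymethoxy)-5-pentylbenzene
Product: 6 1-bromo-2,4-bis(methoxymethoxy)-6-pentylbenzene
Conditions: N-bromosuccinimide (1.0 equiv), MeCN, 0 °C
Reagents that add atoms: N-bromosuccinimide, O=C1CCC(=O)N1Br
Why: electrophilic aromatic bromination of a resorcinol diether goes para to one alkoxy group and ortho to the other, next to the alkyl chain, because the position between the two alkoxy groups is more crowded, as known for orcinol dialkyl ethers.

Step 5
Reactants: 6 1-bromo-2,4-bis(methoxymethoxy)-6-pentylbenzene
Product: 9 2,4-bis(methoxymethoxy)-6-pentylphenol, via the aryllithium 7 (not isolated), via the dimethyl arylboronate 8 (not isolated)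
Conditions: n-BuLi, THF, −78 °C; B(OMe)3, −78 °C to rt; then 30% H2O2, aq. NaOH, 0 °C
Reagents that add atoms: hydrogen peroxide, OO (phenol oxygen of 9); n-butyllithium, [Li]CCCC (lithium of 7 only); trimethyl borate, COB(OC)OC (boron and methoxy groups of 8 only)
Why: bromine–lithium exchange, borylation and oxidative 1,2-migration of the aryl group from boron to oxygen should place the hydroxyl only at the brominated carbon.

Step 6
Reactants: 3 methyl 4-methoxy-6-pentyl-2-(trifluoromethylsulfonyloxy)benzoate; 9 2,4-bis(methoxymethoxy)-6-pentylphenol
Product: 10 methyl 2-[2,4-bis(methoxymethoxy)-6-pentylphenoxy]-4-methoxy-6-pentylbenzoate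
Conditions: Pd(OAc)2 (5 mol%), 2-di-tert-butylphosphino-2′,4′,6′-triisopropylbiphenyl (7.5 mol%), K3PO4, toluene, 100 °C
Reagents that add atoms: none
Why: Buchwald–Hartwig diaryl ether synthesis, in which the triflate ortho to the ester adds readily to zerovalent palladium and the bulky biaryl di-tert-butylphosphine drives C–O reductive elimination from the divalent palladium aryl phenoxide, a step favoured by an electron-poor aryl group and an electron-rich, ortho-substituted phenoxide.

Step 7
Reactants: 10 methyl 2-[2,4-bis(methoxymethoxy)-6-pentylphenoxy]-4-methoxy-6-pentylbenzoate; 11 racemic 2-(phenylsulfonyl)-3-phenyloxaziridine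
Product: 14 racemic 7-[2,4-bis(methoxymethoxy)-6-pentylphenoxy]-3-butyl-5-methoxyphthalide, via the benzylic lithium dienolate 12 (not isolated), via the lithium benzylic alkoxide 13 (not isolated)
Conditions: LiN(i-Pr)2 (1.3 equiv), THF, −78 °C, 45 min; anion added by cannula to 11 (1.6 equiv), THF, −78 °C; −78 °C to rt; aq. NH4Cl
Reagents that add atoms: 2-(phenylsulfonyl)-3-phenyloxaziridine 11, O=S(=O)(N1OC1c1ccccc1)c1ccccc1 (ring oxygen of 14); lithium diisopropylamide, CC(C)N([Li])C(C)C (lithium of 12 and 13 only)
Why: The amide base removes a benzylic proton of the ring A pentyl chain, the only C–H made acidic by conjugation with the ortho ester (the carbanion is an extended ester enolate of ortho-quinodimethane type), and the electrophilic oxygen of the N-sulfonyloxaziridine is transferred to that carbon with loss of the sulfonimine, which restores the aromatic ring and forms the benzylic C–O bond. The closest known reaction type is lateral lithiation of 2-alkyl-6-alkoxybenzoates combined with oxaziridine hydroxylation of carbanions and phthalide formation from 2-(1-hydroxyalkyl)benzoates. On warming, the lithium alkoxide 13 attacks the neighbouring ester carbonyl in a 5-exo-trig acyl substitution and expels methoxide, which closes the γ-lactone. The new stereocentre at C3 of the phthalide is under no control and should form as a racemate, which is harmless because it becomes the ketone carbon in step 8. The step needs site selectivity between the two benzylic CH2 groups and selectivity of the base for C–H over the ester carbonyl: the ring B chain has no conjugating group, the ester is flanked by the aryloxy and pentyl groups and should resist the hindered amide, and adding the anion to an excess of cold oxaziridine should keep it from adding to the sulfonimine by-product.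

Step 8
Reactants: 14 racemic 7-[2,4-bis(methoxymethoxy)-6-pentylphenoxy]-3-butyl-5-methoxyphthalide
Product: 16 2-[2,4-bis(methoxymethoxy)-6-pentylphenoxy]-4-methoxy-6-pentanoylbenzoic acid, via the potassium hydroxy carboxylate 15 (not isolated)
Conditions: KOH, t-BuOH/H2O, 70 °C; then KMnO4 (1.2 equiv), 0 °C to rt; filter MnO2; cold 1 M HCl to pH 3
Reagents that add atoms: potassium hydroxide, [K+].[OH-] (carboxyl oxygen of 16; potassium of 15)
Why: lactone saponification gives a hydroxy carboxylate that cannot re-close while the medium is basic, and alkaline permanganate oxidation of its secondary benzylic alcohol is the classical conversion of 3-alkylphthalides into 2-acylbenzoic acids, which also removes the racemic stereocentre.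

Step 9
Reactants: 16 2-[2,4-bis(methoxymethoxy)-6-pentylphenoxy]-4-methoxy-6-pentanoylbenzoic acid
Product: 17 2-(2,4-dihydroxy-6-pentylphenoxy)-4-methoxy-6-pentanoylbenzoic acid (target)
Conditions: 3 M aq. HCl, THF, 45 °C
Reagents that add atoms: none
Why: acid hydrolysis of the two aryl methoxymethyl acetals, to which the aryl methyl ether, the diaryl ether and the keto acid are stable, with water instead of an alcohol as co-solvent so that the 2-acylbenzoic acid is not turned into a pseudo-ester.

**Compound list**

1 | methyl olivetolate (methyl 2,4-dihydroxy-6-pentylbenzoate) | CCCCCc1cc(O)cc(O)c1C(=O)OC | starting material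
2 | methyl 2-hydroxy-4-methoxy-6-pentylbenzoate | CCCCCc1cc(OC)cc(O)c1C(=O)OC | intermediate
3 | methyl 4-methoxy-6-pentyl-2-(trifluoromethylsulfonyloxy)benzoate | CCCCCc1cc(OC)cc(OS(=O)(=O)C(F)(F)F)c1C(=O)OC | intermediate
4 | olivetol (5-pentylbenzene-1,3-diol) | CCCCCc1cc(O)cc(O)c1 | starting material
5 | 1,3-bis(methoxymethoxy)-5-pentylbenzene | CCCCCc1cc(OCOC)cc(OCOC)c1 | intermediate
6 | 1-bromo-2,4-bis(methoxymethoxy)-6-pentylbenzene | CCCCCc1cc(OCOC)cc(OCOC)c1Br | intermediate
7 | [2,4-bis(methoxymethoxy)-6-pentylphenyl]lithium | CCCCCc1cc(OCOC)cc(OCOC)c1[Li] | intermediate (not isolated)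
8 | dimethyl [2,4-bis(methoxymethoxy)-6-pentylphenyl]boronate | CCCCCc1cc(OCOC)cc(OCOC)c1B(OC)OC | intermediate (not isolated)
9 | 2,4-bis(methoxymethoxy)-6-pentylphenol | CCCCCc1cc(OCOC)cc(OCOC)c1O | intermediate
10 | methyl 2-[2,4-bis(methoxymethoxy)-6-pentylphenoxy]-4-methoxy-6-pentylbenzoate | CCCCCc1cc(OCOC)cc(OCOC)c1Oc1cc(OC)cc(CCCCC)c1C(=O)OC | intermediate
11 | racemic 2-(phenylsulfonyl)-3-phenyloxaziridine | O=S(=O)(N1OC1c1ccccc1)c1ccccc1 | starting material
12 | benzylic lithium derivative (extended ester enolate) of 10, lithiated at C1 of the ring A pentyl chain, racemic | CCCCCc1cc(OCOC)cc(OCOC)c1Oc1cc(OC)cc(C([Li])CCCC)c1C(=O)OC | intermediate (not isolated)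
13 | racemic lithium alkoxide of methyl 2-[2,4-bis(methoxymethoxy)-6-pentylphenoxy]-6-(1-hydroxypentyl)-4-methoxybenzoate | CCCCCc1cc(OCOC)cc(OCOC)c1Oc1cc(OC)cc(C(O[Li])CCCC)c1C(=O)OC | intermediate (not isolated)
14 | racemic 7-[2,4-bis(methoxymethoxy)-6-pentylphenoxy]-3-butyl-5-methoxyphthalide | CCCCCc1cc(OCOC)cc(OCOC)c1Oc1cc(OC)cc2C(CCCC)OC(=O)c12 | intermediate
15 | racemic potassium 2-[2,4-bis(methoxymethoxy)-6-pentylphenoxy]-6-(1-hydroxypentyl)-4-methoxybenzoate | CCCCCc1cc(OCOC)cc(OCOC)c1Oc1cc(OC)cc(C(O)CCCC)c1C(=O)[O-].[K+] | intermediate (not isolated)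
16 | 2-[2,4-bis(methoxymethoxy)-6-pentylphenoxy]-4-methoxy-6-pentanoylbenzoic acid | CCCCCc1cc(OCOC)cc(OCOC)c1Oc1cc(OC)cc(C(=O)CCCC)c1C(=O)O | intermediate
17 | 2-(2,4-dihydroxy-6-pentylphenoxy)-4-methoxy-6-pentanoylbenzoic acid | CCCCCc1cc(O)cc(O)c1Oc1cc(OC)cc(C(=O)CCCC)c1C(=O)O | target

**Step count**

Total: 9 steps. Longest linear sequence: 7 steps (olivetol 4 to 17 through steps 3, 4, 5, 6, 7, 8, 9).

**Steps most likely to fail**

Step 7. Lateral deprotonation at the secondary benzylic position may be slow or incomplete, the carbanion may add to the sulfonimine by-product instead of taking oxygen, and the phthalide may be oxygenated a second time at C3. The fallback sets out from triflate 3 and comes back at phthalide 14; it puts the benzylic oxygen on ring A before the ether coupling, by a radical route. Wohl–Ziegler bromination of 3 (N-bromosuccinimide, azobisisobutyronitrile, PhCF3, 85 °C) at its only benzylic CH2 should give racemic methyl 2-(1-bromopentyl)-4-methoxy-6-(trifluoromethylsulfonyloxy)benzoate F1. Heating this bromide in chlorobenzene at 130 °C should close the lactone with loss of bromomethane to racemic 3-butyl-5-methoxy-7-(trifluoromethylsulfonyloxy)phthalide F2. Palladium-catalysed coupling of that triflate with phenol 9 under the conditions of step 6 would then give 14.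

Step 6. The aryl triflate may be cleaved at sulfur by phenoxide or phosphate, and C–O reductive elimination from the crowded arylpalladium phenoxide may be slow. The fallback sets out from phenol 2 and bromide 6 and comes back at 10. It reverses the roles of the two rings in a copper-catalysed Ullmann ether synthesis (CuI, picolinic acid, K3PO4, DMSO, 110 °C), a system made for hindered diaryl ethers. It makes no compound outside the list (F0), and steps 2 and 5 then fall away.

Step 8. The hydroxy acid may re-lactonise if the medium loses its basicity, and permanganate may over-oxidise the electron-rich aryl ethers or the ring B benzylic CH2. The fallback sets out from 14 and comes back at 16; it avoids the hydroxy carboxylate by reduction and re-oxidation. Reduction of 14 with LiAlH4 (THF, 0 °C) should give racemic 1-{3-[2,4-bis(methoxymethoxy)-6-pentylphenoxy]-2-(hydroxymethyl)-5-methoxyphenyl}pentan-1-ol F3. Swern oxidation ((COCl)2, DMSO, Et3N, CH2Cl2, −78 °C) activates both hydroxyls before base is added and so should give 2-[2,4-bis(methoxymethoxy)-6-pentylphenoxy]-4-methoxy-6-pentanoylbenzaldehyde F4 and not the lactone. Pinnick oxidation of that aldehyde (NaClO2, NaH2PO4, 2-methyl-2-butene, t-BuOH/H2O) would give 16.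

**Further compounds**

F1 | step 7 | racemic methyl 2-(1-bromopentyl)-4-methoxy-6-(trifluoromethylsulfonyloxy)benzoate | CCCCC(Br)c1cc(OC)cc(OS(=O)(=O)C(F)(F)F)c1C(=O)OC
F2 | step 7 | racemic 3-butyl-5-methoxy-7-(trifluoromethylsulfonyloxy)phthalide | CCCCC1OC(=O)c2c(OS(=O)(=O)C(F)(F)F)cc(OC)cc21
F0 | step 6 | none | none
F3 | step 8 | racemic 1-{3-[2,4-bis(methoxymethoxy)-6-pentylphenoxy]-2-(hydroxymethyl)-5-methoxyphenyl}pentan-1-ol | CCCCCc1cc(OCOC)cc(OCOC)c1Oc1cc(OC)cc(C(O)CCCC)c1CO
F4 | step 8 | 2-[2,4-bis(methoxymethoxy)-6-pentylphenoxy]-4-methoxy-6-pentanoylbenzaldehyde | CCCCCc1cc(OCOC)cc(OCOC)c1Oc1cc(OC)cc(C(=O)CCCC)c1C=O
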